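**Strategy.** Daucane numbering: cyclopentane C1–C5 (C1 quaternary, CH3; C2 CHOH; C4 isopropyl carbinol; C5 fusion CH), cycloheptane C1/C5–C10. The cyclopentane holds oxygen at C2 and C4 (1,3) between quaternary C1 and C5. With C4 as a ketone it is therefore the (3+2) adduct of a 2-oxyallyl cation (C3–C4–C5) and an aldehyde silyl enol ether (C1=C2). In an acyclic α-chloro ketone the C6–C10 chain, with the Z C8=C9 olefin and the C6/C10 silyloxy stereocentres, tethers both partners. One operation closes the cycloheptene and the cyclopentanone and sets C1, C2 and C5.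

Key step: step 11

Remark: 5 (otherwise one step from (R)-4-benzyl-1,3-thiazolidine-2-thione and propanoyl chloride) and 11 are taken as purchasable; C1–C10 in all names and explanations are the daucane numbers of the target.

Step 1
Reactants: 1 but-2-yn-1-ol
Product: 3 (Z)-3-iodobut-2-en-1-ol, via cyclic alkenylalanate 2 (not isolated)
Conditions: NaAlH2(OCH2CH2OMe)2, THF, 0 °C to rt; then I2, −78 °C to rt
Reagents that add atoms: iodine, II
Why: Hydroxyl-directed trans-hydroalumination puts aluminium on C3 and iodinolysis with retention should give the (Z)-iodide, which fixes the later cis C7/C10 relationship across C8=C9.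

Step 2
Reactants: 3 (Z)-3-iodobut-2-en-1-ol
Product: 4 (Z)-3-iodobut-2-enal
Conditions: MnO2, CH2Cl2, rt
Reagents that add atoms: none
Why: Neutral allylic oxidation with MnO2 should give the enal without Z/E isomerisation.

Step 3
Reactants: 4 (Z)-3-iodobut-2-enal; 5 (R)-4-benzyl-3-propanoyl-1,3-thiazolidine-2-thione
Product: 7 (R)-4-benzyl-3-[(2R,3R,4Z)-3-hydroxy-5-iodo-2-methylhex-4-enoyl]-1,3-thiazolidine-2-thione, via trichlorotitanium (Z)-enolate 6 (not isolated)
Conditions: 5, TiCl4, i-Pr2NEt, N-methylpyrrolidinone, CH2Cl2, 0 °C; then 4, −78 to 0 °C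
Reagents that add atoms: none
Why: Auxiliary-controlled titanium-enolate syn-aldol addition through a closed chair transition state, in which the benzyl group of the (R)-auxiliary shields one enolate face, should set the C10 carbinol configuration (the methyl-bearing centre is erased in step 6).

Step 4
Reactants: 7 aldol adduct
Product: 8 (R)-4-benzyl-3-[(2R,3R,4Z)-5-iodo-2-methyl-3-(triethylsilyloxy)hex-4-enoyl]-1,3-thiazolidine-2-thione
Conditions: TESOTf, 2,6-lutidine, CH2Cl2, −78 °C
Reagents that add atoms: triethylsilyl trifluoromethanesulfonate, CC[Si](CC)(CC)OS(=O)(=O)C(F)(F)F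
Why: Standard silylation of a secondary aldol hydroxyl at low temperature, which avoids retro-aldol cleavage.

Step 5
Reactants: 8 silylated aldol adduct
Product: 9 (2R,3R,4Z)-5-iodo-2-methyl-3-(triethylsilyloxy)hex-4-enal
Conditions: i-Bu2AlH, CH2Cl2, −78 °C
Reagents that add atoms: none
Why: N-Acyl thiazolidinethiones are reduced directly to aldehydes by i-Bu2AlH with release of the auxiliary, and the alkenyl iodide is inert at −78 °C.

Step 6
Reactants: 9 aldehyde
Product: 10 tert-butyl{[(1E,3S,4Z)-5-iodo-2-methyl-3-(triethylsilyloxy)hexa-1,4-dien-1-yl]oxy}dimethylsilane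
Conditions: TBSOTf, Et3N, CH2Cl2, 0 °C to rt
Reagents that add atoms: tert-butyldimethylsilyl trifluoromethanesulfonate, CC(C)(C)[Si](C)(C)OS(=O)(=O)C(F)(F)F
Why: Soft enolisation and O-silylation of the α-branched aldehyde should give mainly the (E)-enol ether, with the silyloxy group cis to the small methyl and trans to the branched C10 substituent.

Step 7
Reactants: 11 ethyl (R)-4-chloro-3-hydroxybutanoate
Product: 12 ethyl 2-[(2R)-oxiran-2-yl]acetate
Conditions: Ag2O, 1,2-dimethoxyethane, 60 °C
Reagents that add atoms: none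
Why: Silver-oxide-mediated internal SN2 closure at the primary carbon leaves the C6 stereocentre untouched and avoids base-induced elimination to the γ-hydroxy crotonate.

Step 8
Reactants: 10 alkenyl iodide; 12 ethyl 2-[(2R)-oxiran-2-yl]acetate
Product: 15 ethyl (3S,5Z,7S,8E)-9-(tert-butyldimethylsilyloxy)-3-hydroxy-5,8-dimethyl-7-(triethylsilyloxy)nona-5,8-dienoate, via alkenyllithium 13 (not isolated), via alkenylmagnesium bromide 14 (not isolated)
Conditions: t-BuLi (2 equiv), Et2O, −78 °C; MgBr2·OEt2, −78 to −40 °C; then CuI (10 mol %), 12, THF, −40 to −20 °C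
Reagents that add atoms: none
Why: Iodine–lithium exchange with retention of olefin geometry, transmetalation to magnesium and copper-catalysed SN2 opening of the terminal epoxide at its CH2 carbon should form the C7–C8 bond without touching the ester or the C6 stereocentre.

Step 9
Reactants: 15 hydroxy ester
Product: 16 ethyl (3S,5Z,7S,8E)-9-(tert-butyldimethylsilyloxy)-5,8-dimethyl-3,7-bis(triethylsilyloxy)nona-5,8-dienoate
Conditions: TESCl, imidazole, DMF, 0 °C to rt
Reagents that add atoms: chlorotriethylsilane, CC[Si](Cl)(CC)CC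
Why: Standard silylation, which also prevents O-alkylation of C3 by the C6 hydroxyl (furanone formation) in steps 10 and 11.

Step 10
Reactants: 16 bis(triethylsilyl) ester
Product: 17 (4S,6Z,8S,9E)-10-(tert-butyldimethylsilyloxy)-1-chloro-6,9-dimethyl-4,8-bis(triethylsilyloxy)deca-6,9-dien-2-one
Conditions: ICH2Cl, MeLi·LiBr, THF/Et2O, −78 °C; AcOH quench
Reagents that add atoms: chloroiodomethane, ClCI
Why: Chloromethyllithium generated in situ adds once to the ester because the tetrahedral lithium alkoxide is stable at −78 °C (ester-to-chloromethyl-ketone homologation).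

Step 11
Reactants: 17 α-chloro ketone
Product: 20 (3S,3aS,4S,8S,8aS)-3-(tert-butyldimethylsilyloxy)-3a,6-dimethyl-4,8-bis(triethylsilyloxy)-3,3a,4,7,8,8a-hexahydroazulen-1(2H)-one, via 2-oxyallyl cation 18 (not isolated), via enolate-oxocarbenium zwitterion 19 (not isolated)
Conditions: Et3N, LiClO4 (3 M), Et2O, 0 °C to rt, 0.005 M
Reagents that add atoms: none
Why: Et3N enolises the chloro ketone towards C5 and the LiClO4 medium ionises the C3–Cl bond to the 2-oxyallyl cation 18; the enol-ether carbon C1 adds to the substituted terminus C5, and the enolate carbon C3 of zwitterion 19 then collapses onto the silyloxocarbenium carbon C2, i.e. a stepwise (3+2) cycloaddition. The closest known reaction type is the (3+2) cyclopentanone annulation of 2-oxyallyl cations with silyl enol ethers, vinyl sulfides and indoles, and the cation is generated as in intramolecular (4+3) cycloadditions of α-chloro ketones. The cycloheptene closes 7-exo-trig at C5 (attack at C3 would need a nine-membered ring), and the cyclopentanone closes in a 5-(enolendo)-exo-trig aldol-type step that is the second bond of the cycloaddition. C5 is controlled by C6 (W-shaped oxyallyl with the C6 hydrogen eclipsing the oxyallyl oxygen, so C4 ends trans to the C6 silyloxy group), C1 by C10 (the C10 silyloxy group turns away from the C1 methyl and ends trans to it), the cis ring fusion by face-to-face stacking of the tethered π systems (and by equilibration at the enolisable C5 under Et3N), and C2 by suprafacial use of the (E)-enol ether, which places the silyloxy group cis to the C1 methyl. The step needs C5-over-C3 regioselectivity, C- over O-closure and ring closure faster than desilylation or Favorskii rearrangement; the tether length, the reversibility of O-closure (a silyl acetal that re-ionises) and the aprotic, non-nucleophilic medium should secure them.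

Step 12
Reactants: 20 bicyclic ketone
Product: 21 (1R,3S,3aS,4S,8S,8aS)-3-(tert-butyldimethylsilyloxy)-1-isopropyl-3a,6-dimethyl-4,8-bis(triethylsilyloxy)-1,2,3,3a,4,7,8,8a-octahydroazulen-1-ol
Conditions: i-PrMgCl, CeCl3, THF, −78 to 0 °C
Reagents that add atoms: isopropylmagnesium chloride, CC(C)[Mg]Cl
Why: The non-basic organocerium reagent suppresses enolisation, β-hydride reduction and β-elimination, and should attack the ketone anti to the vicinal C5–C6 bond (convex face of the cis-fused bicycle), giving isopropyl cis to H-5 and the C4 hydroxyl cis to C6.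

Step 13
Reactants: 21 tertiary alcohol
Product: 22 (1R,3S,3aR,4S,8S,8aS)-3-(tert-butyldimethylsilyloxy)-1-isopropyl-3a,6-dimethyl-1,2,3,3a,4,7,8,8a-octahydroazulene-1,4,8-triol
Conditions: PPTS, MeOH/CH2Cl2, 0 °C to rt
Reagents that add atoms: none
Why: Mild acid-catalysed methanolysis cleaves the two secondary triethylsilyl ethers much faster than the hindered tert-butyldimethylsilyl ether at C2.

Step 14
Reactants: 22 triol
Product: 23 8α,9α-epoxide of 22 (oxirane cis to the C10 hydroxyl, trans to the C6 hydroxyl and to CH3 on C1)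
Conditions: VO(acac)2 (cat.), t-BuOOH, CH2Cl2, 0 °C to rt
Reagents that add atoms: tert-butyl hydroperoxide, CC(C)(C)OO
Why: Vanadium-catalysed epoxidation directed by the allylic C10 hydroxyl should deliver oxygen syn to it, as for cyclic allylic alcohols, which is the face required for the C8/C9 stereocentres.

Step 15
Reactants: 23 epoxy triol
Product: 24 6,10-bis-O-[(Z)-2-methylbut-2-enoyl] derivative of 23 (C2 silyl ether, C4 tertiary alcohol free)
Conditions: angelic acid, 2,4,6-trichlorobenzoyl chloride, Et3N, toluene, rt; then 23, 80 °C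
Reagents that add atoms: angelic acid ((Z)-2-methylbut-2-enoic acid), C/C=C(/C)C(=O)O
Why: Yamaguchi-type mixed-anhydride esterification without DMAP acylates hindered secondary alcohols with angelic acid without isomerisation to the tiglate, and the tertiary C4 hydroxyl should not react.

Step 16
Reactants: 24 bis-angelate silyl ether
Product: 25 target CNP0265715.3 (6,10-di-O-angeloyl-8α,9α-epoxy-cis-daucane-2,4-diol)
Conditions: HF·pyridine, pyridine, THF, 0 °C to rt
Reagents that add atoms: none
Why: Buffered fluoride desilylation should free the C2 hydroxyl while leaving the epoxide and the angelates intact and avoiding base-induced acyl migration.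

**Compound list**

1 | but-2-yn-1-ol | CC#CCO | starting material
2 | sodium 2,2-bis(2-methoxyethoxy)-3-methyl-2,5-dihydro-1,2-oxaluminol-2-uide (cyclic alkenylalanate) | CC1=CCO[Al-]1(OCCOC)OCCOC.[Na+] | intermediate
3 | (Z)-3-iodobut-2-en-1-ol | C/C(I)=C/CO | intermediate
4 | (Z)-3-iodobut-2-enal | C/C(I)=C/C=O | intermediate
5 | (R)-4-benzyl-3-propanoyl-1,3-thiazolidine-2-thione | CCC(=O)N1[C@H](Cc2ccccc2)CSC1=S | starting material
6 | trichlorotitanium (Z)-enolate of 5 | C/C=C(\O[Ti](Cl)(Cl)Cl)N1[C@H](Cc2ccccc2)CSC1=S | intermediate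
7 | (R)-4-benzyl-3-[(2R,3R,4Z)-3-hydroxy-5-iodo-2-methylhex-4-enoyl]-1,3-thiazolidine-2-thione | C/C(I)=C/[C@H](O)[C@@H](C)C(=O)N1[C@H](Cc2ccccc2)CSC1=S | intermediate
8 | (R)-4-benzyl-3-[(2R,3R,4Z)-5-iodo-2-methyl-3-(triethylsilyloxy)hex-4-enoyl]-1,3-thiazolidine-2-thione | C/C(I)=C/[C@H](O[Si](CC)(CC)CC)[C@@H](C)C(=O)N1[C@H](Cc2ccccc2)CSC1=S | intermediate
9 | (2R,3R,4Z)-5-iodo-2-methyl-3-(triethylsilyloxy)hex-4-enal | C/C(I)=C/[C@H](O[Si](CC)(CC)CC)[C@@H](C)C=O | intermediate
10 | tert-butyl{[(1E,3S,4Z)-5-iodo-2-methyl-3-(triethylsilyloxy)hexa-1,4-dien-1-yl]oxy}dimethylsilane | C/C(I)=C/[C@H](O[Si](CC)(CC)CC)/C(C)=C/O[Si](C)(C)C(C)(C)C | intermediate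
11 | ethyl (R)-4-chloro-3-hydroxybutanoate | CCOC(=O)C[C@@H](O)CCl | starting material
12 | ethyl 2-[(2R)-oxiran-2-yl]acetate | CCOC(=O)C[C@@H]1CO1 | intermediate
13 | (Z)-alkenyllithium from 10 (Li in place of I) | [Li]/C(C)=C\[C@H](O[Si](CC)(CC)CC)/C(C)=C/O[Si](C)(C)C(C)(C)C | intermediate
14 | (Z)-alkenylmagnesium bromide from 13 | Br[Mg]/C(C)=C\[C@H](O[Si](CC)(CC)CC)/C(C)=C/O[Si](C)(C)C(C)(C)C | intermediate
15 | ethyl (3S,5Z,7S,8E)-9-(tert-butyldimethylsilyloxy)-3-hydroxy-5,8-dimethyl-7-(triethylsilyloxy)nona-5,8-dienoate | CCOC(=O)C[C@@H](O)C/C(C)=C\[C@H](O[Si](CC)(CC)CC)/C(C)=C/O[Si](C)(C)C(C)(C)C | intermediate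
16 | ethyl (3S,5Z,7S,8E)-9-(tert-butyldimethylsilyloxy)-5,8-dimethyl-3,7-bis(triethylsilyloxy)nona-5,8-dienoate | CCOC(=O)C[C@@H](O[Si](CC)(CC)CC)C/C(C)=C\[C@H](O[Si](CC)(CC)CC)/C(C)=C/O[Si](C)(C)C(C)(C)C | intermediate
17 | (4S,6Z,8S,9E)-10-(tert-butyldimethylsilyloxy)-1-chloro-6,9-dimethyl-4,8-bis(triethylsilyloxy)deca-6,9-dien-2-one | ClCC(=O)C[C@@H](O[Si](CC)(CC)CC)C/C(C)=C\[C@H](O[Si](CC)(CC)CC)/C(C)=C/O[Si](C)(C)C(C)(C)C | intermediate
18 | 2-oxyallyl cation (zwitterion) from 17, C3–C4–C5 | [CH2+]C([O-])=C[C@@H](O[Si](CC)(CC)CC)C/C(C)=C\[C@H](O[Si](CC)(CC)CC)/C(C)=C/O[Si](C)(C)C(C)(C)C | intermediate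
19 | cycloheptene zwitterion after C1–C5 bond formation (C3=C4 enolate on C5, C2 silyloxocarbenium on C1) | CC[Si](CC)(CC)O[C@H]1CC(C)=C[C@H](O[Si](CC)(CC)CC)[C@@](C=[O+][Si](C)(C)C(C)(C)C)(C)[C@@H]1C([O-])=C | intermediate
20 | (3S,3aS,4S,8S,8aS)-3-(tert-butyldimethylsilyloxy)-3a,6-dimethyl-4,8-bis(triethylsilyloxy)-3,3a,4,7,8,8a-hexahydroazulen-1(2H)-one | CC[Si](CC)(CC)O[C@H]1CC(C)=C[C@H](O[Si](CC)(CC)CC)[C@@]2(C)[C@@H]1C(=O)C[C@@H]2O[Si](C)(C)C(C)(C)C | intermediate
21 | (1R,3S,3aS,4S,8S,8aS)-3-(tert-butyldimethylsilyloxy)-1-isopropyl-3a,6-dimethyl-4,8-bis(triethylsilyloxy)-1,2,3,3a,4,7,8,8a-octahydroazulen-1-ol | CC[Si](CC)(CC)O[C@H]1CC(C)=C[C@H](O[Si](CC)(CC)CC)[C@@]2(C)[C@@H]1[C@](O)(C(C)C)C[C@@H]2O[Si](C)(C)C(C)(C)C | intermediate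
22 | (1R,3S,3aR,4S,8S,8aS)-3-(tert-butyldimethylsilyloxy)-1-isopropyl-3a,6-dimethyl-1,2,3,3a,4,7,8,8a-octahydroazulene-1,4,8-triol | O[C@H]1CC(C)=C[C@H](O)[C@@]2(C)[C@@H]1[C@](O)(C(C)C)C[C@@H]2O[Si](C)(C)C(C)(C)C | intermediate
23 | 8α,9α-epoxide of 22 (oxirane cis to the C10 hydroxyl) | O[C@H]1C[C@]2(C)O[C@@H]2[C@H](O)[C@@]2(C)[C@@H]1[C@](O)(C(C)C)C[C@@H]2O[Si](C)(C)C(C)(C)C | intermediate
24 | 6,10-bis-O-[(Z)-2-methylbut-2-enoyl] derivative of 23 | C/C=C(/C)C(=O)O[C@H]1C[C@]2(C)O[C@@H]2[C@H](OC(=O)/C(C)=C\C)[C@@]2(C)[C@@H]1[C@](O)(C(C)C)C[C@@H]2O[Si](C)(C)C(C)(C)C | intermediate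
25 | CNP0265715.3, 6,10-di-O-angeloyl-8α,9α-epoxy-cis-daucane-2,4-diol | C/C=C(/C)C(=O)O[C@H]1C[C@]2(C)O[C@@H]2[C@H](OC(=O)/C(C)=C\C)[C@@]2(C)[C@@H]1[C@](O)(C(C)C)C[C@@H]2O | target

**Step count and risks**

Total step count: 16. Longest linear sequence: 15 steps (steps 1–6 and 8–16, from but-2-yn-1-ol); step 7 is a one-step side branch.

Steps most likely to fail:

1. Step 11 (key cycloaddition). The oxyallyl cation may be diverted by Favorskii rearrangement or chloride return, the zwitterion may close through oxygen or lose its silyl group before the second bond forms, and the face selection by C6 and C10 or the cis fusion may be poor. Fallback: the two rings are closed in separate, individually known operations. It sets out from 17. Et3N in CF3CH2OH at rt should effect intramolecular C-alkylation of the enol ether by the oxyallyl cation with transfer of the silyl group to the solvent, giving the cycloheptene keto aldehyde F1. LiN(SiMe3)2 in THF at −78 °C should then deprotonate the methyl ketone kinetically, and the enolate adds to the non-enolisable aldehyde to give the hydroxy ketone F2. TBSOTf/2,6-lutidine silylates the C2 hydroxyl, and the sequence comes back to the route at 20.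

2. Step 12 (isopropyl addition). Enolisation of the hindered ketone, reduction by β-hydride transfer from the secondary organometallic, β-elimination of a silyloxy group or attack from the wrong face may compete. Fallback: the isopropyl group is brought in as an sp2 nucleophile that cannot transfer hydride. It sets out from 20. 2-Propenylmagnesium bromide/CeCl3 (THF, −78 °C) should give the isopropenyl carbinol F3. Hydrogenation with RhCl(PPh3)3/H2 in benzene should then saturate only the 1,1-disubstituted olefin, leaving the trisubstituted C8=C9 olefin, and the sequence comes back at 21.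

3. Step 14 (directed epoxidation). The homoallylic C6 hydroxyl, which lies on the opposite face, may direct oxygen to the β face, or may open the new epoxide at C9 transannularly. Fallback: the esters are installed first and the oxirane is built by anti addition and closure. It sets out from 22. Esterification as in step 15 should give the bis-angelate olefin F4. NBS in aqueous 1,2-dimethoxyethane should form the bromonium ion anti to the allylic C10 ester, with water opening at tertiary C8 to give the 9β-bromo-8α-hydroxy compound F5; the electron-poor angelate olefins do not react. Ag2O in CH2Cl2 then closes the oxirane with inversion at C9, and the sequence comes back at 24.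

**Further compounds**

F1 | step 11 | cycloheptene keto aldehyde: C1 bears CH3 and CHO, C5 bears acetyl, C6 and C10 triethylsilyloxy | CC[Si](CC)(CC)O[C@H]1CC(C)=C[C@H](O[Si](CC)(CC)CC)[C@@](C=O)(C)[C@@H]1C(C)=O
F2 | step 11 | C2-hydroxy analogue of 20 (β-hydroxy cyclopentanone) | CC[Si](CC)(CC)O[C@H]1CC(C)=C[C@H](O[Si](CC)(CC)CC)[C@@]2(C)[C@@H]1C(=O)C[C@@H]2O
F3 | step 12 | isopropenyl analogue of 21 (prop-1-en-2-yl on C4) | CC[Si](CC)(CC)O[C@H]1CC(C)=C[C@H](O[Si](CC)(CC)CC)[C@@]2(C)[C@@H]1[C@](O)(C(C)=C)C[C@@H]2O[Si](C)(C)C(C)(C)C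
F4 | step 14 | 6,10-bis-O-angeloyl derivative of 22 (C8=C9 olefin) | C/C=C(/C)C(=O)O[C@H]1CC(C)=C[C@H](OC(=O)/C(C)=C\C)[C@@]2(C)[C@@H]1[C@](O)(C(C)C)C[C@@H]2O[Si](C)(C)C(C)(C)C
F5 | step 14 | 9β-bromo-8α-hydroxy bromohydrin of F4 | C/C=C(/C)C(=O)O[C@H]1C[C@](C)(O)[C@@H](Br)[C@H](OC(=O)/C(C)=C\C)[C@@]2(C)[C@@H]1[C@](O)(C(C)C)C[C@@H]2O[Si](C)(C)C(C)(C)C
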